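**Retrosynthetic overview**

1. Numbering: indenone C1 (ring C=O), C2 (azulenyl), C3 (methyl), C3a/C7a (fusion), C4 (isobutyryl), C7 (methyl). The five-membered ring is ring A, the benzene ring is ring B. Ring A is the only ring made, and it is made last; ring B and the azulene are bought intact.
2. Last disconnection: the C3–C3a bond of ring A, with loss of water, back to the open-chain 2-azulenyl-1-aryl-butane-1,3-dione 9 (C3 = acetyl carbonyl carbon, C3a = free C–H of ring B).
3. Enabling feature: C3a–H sits on ring B between C4 (isobutyryl) and C7a (aroyl C1). The isobutyryl oxygen is a built-in directing group that lets iridium insert into C3a–H. This reverses the polarity of a doubly acyl-flanked acceptor carbon so that it adds to the C3 carbonyl, a second acceptor; dehydration then sets C2=C3.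
4. 9 comes from guaiazulene 8 (nucleophilic C3–H) and diazo diketone 7 by rhodium-carbene C–H functionalisation (C2–azulene bond).
5. 7 comes from 3-bromo-4-methylbenzoic acid 1 by Grignard acylation (isobutyryl), Stille acetylation, Claisen condensation and diazo transfer.

Key step: step 6

Assumption: the target is treated as drawn, without stereocentre or fixed axis; 9 is used as its racemic keto–enol mixture and 10 is a diastereomer mixture, since both stereocentres vanish in the dehydration.

**Route**

Step 1
Reactants: 1 3-bromo-4-methylbenzoic acid
Product: 3 1-(3-bromo-4-methylphenyl)-2-methylpropan-1-one, via 3-bromo-4-methylbenzoyl chloride 2 (not isolated)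
Conditions: (COCl)2, DMF (cat.), CH2Cl2, 0 °C to rt, evaporate; then iPrMgCl, CuI (5 mol%), THF, −78 °C
Reagents that add atoms: oxalyl chloride ClC(=O)C(=O)Cl (chlorine of 2); isopropylmagnesium chloride CC(C)[Mg]Cl
Why: Acid chloride formation followed by copper-catalysed acylation of a Grignard reagent should give the ketone without over-addition at −78 °C, and the aryl bromide should be inert because bromine–magnesium exchange does not occur under these conditions.

Step 2
Reactants: 3 1-(3-bromo-4-methylphenyl)-2-methylpropan-1-one
Product: 5 1-(3-acetyl-4-methylphenyl)-2-methylpropan-1-one, via ethyl enol ether 4 (not isolated)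
Conditions: tributyl(1-ethoxyvinyl)stannane, Pd(PPh3)4 (5 mol%), toluene, 100 °C; then 2 M HCl, THF, rt
Reagents that add atoms: tributyl(1-ethoxyvinyl)stannane CCCC[Sn](CCCC)(CCCC)C(=C)OCC; water O
Why: Stille coupling of the aryl bromide with the 1-ethoxyvinylstannane installs a masked acetyl group that dilute acid unveils by enol ether hydrolysis, while the hindered isobutyryl ketone is untouched.

Step 3
Reactants: 5 1-(3-acetyl-4-methylphenyl)-2-methylpropan-1-one
Product: 6 1-[2-methyl-5-(2-methylpropanoyl)phenyl]butane-1,3-dione
Conditions: NaH (2.5 equiv), EtOAc (5 equiv), THF, 0 °C to reflux; then aq. HCl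
Reagents that add atoms: ethyl acetate CCOC(C)=O
Why: Claisen condensation should be selective because only the methyl ketone forms an enolate whose C-acetylation product is held as the stable sodium β-diketonate, whereas acylation at the isobutyryl methine would give a non-enolisable diketone that reverts.

Step 4
Reactants: 6 1-[2-methyl-5-(2-methylpropanoyl)phenyl]butane-1,3-dione
Product: 7 2-diazo-1-[2-methyl-5-(2-methylpropanoyl)phenyl]butane-1,3-dione
Conditions: 4-acetamidobenzenesulfonyl azide, Et3N, MeCN, 0 °C to rt
Reagents that add atoms: 4-acetamidobenzenesulfonyl azide CC(=O)Nc1ccc(cc1)S(=O)(=O)N=[N+]=[N-]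
Why: Regitz diazo transfer from the sulfonyl azide to the doubly activated methylene of the 1,3-diketone is general and should leave the far less acidic isobutyryl ketone alone.

Step 5
Reactants: 7 2-diazo-1-[2-methyl-5-(2-methylpropanoyl)phenyl]butane-1,3-dione; 8 guaiazulene
Product: 9 2-[3,8-dimethyl-5-(propan-2-yl)azulen-1-yl]-1-[2-methyl-5-(2-methylpropanoyl)phenyl]butane-1,3-dione
Conditions: Rh2(OAc)4 (2 mol%), 8 (2 equiv), ClCH2CH2Cl, 80 °C, slow addition of 7
Reagents that add atoms: none
Why: Carbene C–H functionalisation of an electron-rich arene: the electrophilic rhodium carbene from 7 should be attacked by C3 of guaiazulene, the only free nucleophilic position of its five-membered ring, and proton transfer from the tropylium-type zwitterion restores the azulene, the new C2 stereocentre being formed racemic and removed again in step 6.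

Step 6
Reactants: 9 2-[3,8-dimethyl-5-(propan-2-yl)azulen-1-yl]-1-[2-methyl-5-(2-methylpropanoyl)phenyl]butane-1,3-dione
Product: 11 2-[3,8-dimethyl-5-(propan-2-yl)azulen-1-yl]-3,7-dimethyl-4-(2-methylpropanoyl)-1H-inden-1-one (target CNP0225119.0), via 3-hydroxyindan-1-one aldol 10 (not isolated)
Conditions: [Ir(cod)2][B(3,5-(CF3)2C6H3)4] (10 mol%), rac-BINAP (10 mol%), PhCl, 135 °C, sealed tube, Ar
Reagents that add atoms: none
Why: Proposed new method: the cationic monovalent iridium–BINAP complex should bind the isobutyryl oxygen on C4 and insert into the adjacent C3a–H bond to give a five-membered acyl-chelated aryl iridium hydride, after which the keto form of the C3 acetyl carbonyl inserts into the Ir–C3a bond, O–H reductive elimination releases aldol 10, and loss of water across C2–C3 (acidic C2–H, tertiary benzylic C3–OH) gives the indenone. The closest known reaction type is the cationic iridium–bisphosphine-catalysed, acyl-directed cyclodehydration of meta-acyl aryloxy ketones to 4-acylbenzofurans, in which an aryl C–H bond ortho to a ketone adds to a tethered ketone and the carbinol dehydrates; here the tether is a β-diketone and the new ring is carbocyclic. Ring A closes by 5-exo-trig attack of the metalated C3a on the C3 carbonyl carbon, a union of two acceptor carbons made possible by polarity reversal at C3a. The stereocentres at C2 and C3 of 10 are not controlled and both disappear on dehydration, so the target forms without any stereochemical element. The step needs site selectivity for C3a–H over C5–H and the azulene C–H bonds and chemoselectivity for the acetyl carbonyl; both should follow from geometry, since only C3a–H is ortho to the directing isobutyryl group and within five-ring reach of C3, while metalation at C5 is reversible and unproductive.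

**Compound list**

1 | 3-bromo-4-methylbenzoic acid | Cc1ccc(C(=O)O)cc1Br | starting material
2 | 3-bromo-4-methylbenzoyl chloride (not isolated) | Cc1ccc(C(=O)Cl)cc1Br | intermediate
3 | 1-(3-bromo-4-methylphenyl)-2-methylpropan-1-one | Cc1ccc(C(=O)C(C)C)cc1Br | intermediate
4 | 1-[3-(1-ethoxyethenyl)-4-methylphenyl]-2-methylpropan-1-one (ethyl enol ether, not isolated) | CCOC(=C)c1cc(C(=O)C(C)C)ccc1C | intermediate
5 | 1-(3-acetyl-4-methylphenyl)-2-methylpropan-1-one | CC(=O)c1cc(C(=O)C(C)C)ccc1C | intermediate
6 | 1-[2-methyl-5-(2-methylpropanoyl)phenyl]butane-1,3-dione | CC(=O)CC(=O)c1cc(C(=O)C(C)C)ccc1C | intermediate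
7 | 2-diazo-1-[2-methyl-5-(2-methylpropanoyl)phenyl]butane-1,3-dione | CC(=O)C(=[N+]=[N-])C(=O)c1cc(C(=O)C(C)C)ccc1C | intermediate
8 | guaiazulene (1,4-dimethyl-7-(propan-2-yl)azulene) | c1cc(C)c2cc(C(C)C)ccc(C)c1-2 | starting material
9 | 2-[3,8-dimethyl-5-(propan-2-yl)azulen-1-yl]-1-[2-methyl-5-(2-methylpropanoyl)phenyl]butane-1,3-dione (racemic at C2, keto–enol mixture) | CC(=O)C(c1cc(C)c2cc(C(C)C)ccc(C)c1-2)C(=O)c1cc(C(=O)C(C)C)ccc1C | intermediate
10 | 2-[3,8-dimethyl-5-(propan-2-yl)azulen-1-yl]-3-hydroxy-3,7-dimethyl-4-(2-methylpropanoyl)-2,3-dihydro-1H-inden-1-one (diastereomer mixture, not isolated) | CC1(O)C(c2cc(C)c3cc(C(C)C)ccc(C)c2-3)C(=O)c2c(C)ccc(C(=O)C(C)C)c21 | intermediate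
11 | 2-[3,8-dimethyl-5-(propan-2-yl)azulen-1-yl]-3,7-dimethyl-4-(2-methylpropanoyl)-1H-inden-1-one (CNP0225119.0, no stereocentre) | CC1=C(c2cc(C)c3cc(C(C)C)ccc(C)c2-3)C(=O)c2c(C)ccc(C(=O)C(C)C)c21 | target

**Step count and risks**

Total steps: 6. Longest linear sequence: 6 steps (1 to 11); guaiazulene 8 enters in step 5.

Steps most likely to fail:

1. Step 6 (Proposed new method). What may go wrong: the catalyst may be taken out of the cycle by chelation to the enol(ate) form of the β-diketone or by π-binding to the azulene, so that C–H insertion does not turn over. The water released may also cleave the diketone by retro-Claisen deacylation before ring closure. The fallback uses known chemistry, sets out from 9 and comes back at 11. The sodium enolate of 9 (NaH, THF, 0 °C) is O-triflated with N-phenylbis(trifluoromethanesulfonimide) at the less hindered acetyl oxygen. The chelated U-shaped enolate places the triflate cis to the aroyl group and should give (Z)-enol triflate F1. Treatment with Pd(OAc)2, PCy3·HBF4, K2CO3 and pivalic acid in DMA at 110 °C then effects an intramolecular direct C–H alkenylation: oxidative addition of zerovalent palladium into the C3–O bond, pivalate-assisted concerted metalation–deprotonation of C3a–H (the most acidic C–H of ring B, between two acyl-bearing carbons) and reductive elimination from the six-membered palladacycle. This forms the same C3–C3a bond and gives 11 directly.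

2. Step 5. What may go wrong: the rhodium carbene may be consumed faster by intramolecular insertion into the benzylic C–H of the neighbouring ring methyl, by Wolff rearrangement or by dimerisation than by attack of the hindered azulene C3 (peri to the C4 methyl). The fallback avoids carbenes, sets out from 7 and comes back at 9. Oxidation with dimethyldioxirane (acetone, 0 °C) turns the diazo carbon into a ketone and gives vicinal tricarbonyl F2. Guaiazulene 8 then adds through C3 to the central, most electrophilic carbonyl (CH2Cl2, rt; Friedel–Crafts hydroxyalkylation) to give tertiary carbinol F3. Ionic hydrogenation (Et3SiH, CF3CO2H, CH2Cl2, 0 °C) removes the hydroxyl group through the azulene-stabilised cation and should deliver 9.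

3. Step 3. What may go wrong: unselective enolisation and aldol self-condensation of methyl ketone 5 under sodium hydride may compete with C-acetylation. The fallback sets out from 5 and comes back at 6. Condensation with N,N-dimethylacetamide dimethyl acetal (neat, 110 °C) proceeds under neutral conditions and only a CH3–C=O group can undergo it; it should give enaminone F4. Hydrolysis (1 M HCl, THF, rt) then gives 6.

**Further compounds**

F1 | step 6 | (2Z)-3-[3,8-dimethyl-5-(propan-2-yl)azulen-1-yl]-4-[2-methyl-5-(2-methylpropanoyl)phenyl]-4-oxobut-2-en-2-yl trifluoromethanesulfonate | C/C(OS(=O)(=O)C(F)(F)F)=C(\c1cc(C)c2cc(C(C)C)ccc(C)c1-2)C(=O)c1cc(C(=O)C(C)C)ccc1C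
F2 | step 5 | 1-[2-methyl-5-(2-methylpropanoyl)phenyl]butane-1,2,3-trione | CC(=O)C(=O)C(=O)c1cc(C(=O)C(C)C)ccc1C
F3 | step 5 | 2-[3,8-dimethyl-5-(propan-2-yl)azulen-1-yl]-2-hydroxy-1-[2-methyl-5-(2-methylpropanoyl)phenyl]butane-1,3-dione (racemic) | CC(=O)C(O)(c1cc(C)c2cc(C(C)C)ccc(C)c1-2)C(=O)c1cc(C(=O)C(C)C)ccc1C
F4 | step 3 | (2E)-3-(dimethylamino)-1-[2-methyl-5-(2-methylpropanoyl)phenyl]but-2-en-1-one | C/C(=C\C(=O)c1cc(C(=O)C(C)C)ccc1C)N(C)C
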